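**Assumptions.** The SMILES is read as (3R,4R,5R,7R,9R,10S)-3α,9β-bis(3-methylbut-2-enoyloxy)-10βH-eremophil-11-en-8-one, a cis-fused decalin. Decalin compounds are named with eremophilane numbering (ring A = C1–C5, C10; ring B = C5–C10; C14 on C5, C15 on C4, isopropenyl C11–C13 on C7; β = face of C14). Compounds 1 and 10 and all named reagents are taken as commercially available.

**Retrosynthetic overview**
1. Target ⇐ CuH 1,4-reduction of a 7-isopropenyl Δ6-en-8-one ⇐ Stille coupling of an α-iodoenone ⇐ ring-B enone; the labile α-isopropenyl ketone is made last, under neutral conditions.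
2. Ring-B enone ⇐ Saegusa oxidation of a regiodefined C7=C8 silyl enol ether; C9–O by α′-hydroxylation; C3 ester by Mitsunobu inversion.
3. Key disconnection, in place of a Robinson annulation: Lewis-acid Diels–Alder of 2-silyloxybutadiene onto an enantiopure ring-A cyclohex-1-enecarbaldehyde. It closes ring B and sets the C5 quaternary centre and the cis fusion anti to the C4 methyl; the CHO becomes the C14 methyl.
4. Dienophile ⇐ 2-methylcyclohex-2-enone: CBS reduction (C3), anti hydroboration (C4), enol triflate formylation.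
5. Ring order: ring A is bought as a cyclohexenone; ring B is formed by the [4+2].

**Route**

Step 1
Reactants: 1 2-methylcyclohex-2-en-1-one
Product: 2 (S)-2-methylcyclohex-2-en-1-ol
Conditions: (R)-Me-CBS (10 mol %), BH3·SMe2, THF, −20 °C; MeOH quench
Reagents that add atoms: none
Why: Corey–Bakshi–Shibata reduction; the alkenyl carbon acts as the large group, so the catalyst (antipode chosen to give the S alcohol) sets the future C3 carbinol.

Step 2
Reactants: 2 (S)-2-methylcyclohex-2-en-1-ol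
Product: 3 (S)-tert-butyldimethyl[(2-methylcyclohex-2-en-1-yl)oxy]silane
Conditions: TBSCl, imidazole, DMF, rt
Reagents that add atoms: tert-butyldimethylsilyl chloride, CC(C)(C)[Si](C)(C)Cl
Why: Standard O-silylation; the bulky ether is needed to steer step 3 and to survive steps 3–10.

Step 3
Reactants: 3 (S)-tert-butyldimethyl[(2-methylcyclohex-2-en-1-yl)oxy]silane
Product: 5 (1S,2R,3S)-3-[(tert-butyldimethylsilyl)oxy]-2-methylcyclohexan-1-ol, via alkylborane 4 (not isolated)
Conditions: BH3·THF, THF, 0 °C → rt; then NaOH, H2O2, 0 °C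
Reagents that add atoms: hydrogen peroxide, OO
Why: Hydroboration–oxidation; boron adds to the less substituted alkene carbon on the face anti to the pseudo-axial allylic OTBS, so H enters C2 trans to the silyloxy group and the methyl (future C15) ends cis to it.

Step 4
Reactants: 5 (1S,2R,3S)-3-[(tert-butyldimethylsilyl)oxy]-2-methylcyclohexan-1-ol
Product: 6 (2S,3S)-3-[(tert-butyldimethylsilyl)oxy]-2-methylcyclohexan-1-one
Conditions: Dess–Martin periodinane, NaHCO3, CH2Cl2, rt
Reagents that add atoms: none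
Why: Dess–Martin oxidation under buffered conditions does not epimerise the α-methyl centre or eliminate the β-silyloxy group.

Step 5
Reactants: 6 (2S,3S)-3-[(tert-butyldimethylsilyl)oxy]-2-methylcyclohexan-1-one
Product: 8 (5S,6S)-5-[(tert-butyldimethylsilyl)oxy]-6-methylcyclohex-1-en-1-yl trifluoromethanesulfonate, via potassium enolate 7 (not isolated)
Conditions: KHMDS, THF, −78 °C; then PhNTf2, −78 → 0 °C; aq. NH4Cl
Reagents that add atoms: N-phenylbis(trifluoromethanesulfonimide), FC(F)(F)S(=O)(=O)N(c1ccccc1)S(=O)(=O)C(F)(F)F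
Why: Kinetic enolisation at the unsubstituted α-CH2 (away from the CHMe centre) followed by O-triflation; the methyl centre is untouched.

Step 6
Reactants: 8 (5S,6S)-5-[(tert-butyldimethylsilyl)oxy]-6-methylcyclohex-1-en-1-yl trifluoromethanesulfonate
Product: 9 (5S,6R)-5-[(tert-butyldimethylsilyl)oxy]-6-methylcyclohex-1-ene-1-carbaldehyde
Conditions: Pd(PPh3)4 (5 mol %), CO (1 atm), Bu3SnH (slow addition), THF, 50 °C
Reagents that add atoms: carbon monoxide, [C-]#[O+]
Why: Palladium-catalysed reductive carbonylation (Stille formylation) of the vinyl triflate gives the enal dienophile; the formyl carbon is the future C14.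

Step 7
Reactants: 10 but-3-en-2-one
Product: 11 (buta-1,3-dien-2-yloxy)triisopropylsilane
Conditions: TIPSOTf, Et3N, Et2O, 0 °C → rt
Reagents that add atoms: triisopropylsilyl trifluoromethanesulfonate, CC(C)[Si](C(C)C)(C(C)C)OS(=O)(=O)C(F)(F)F
Why: Soft enolisation and O-silylation of methyl vinyl ketone gives the 2-silyloxy diene.

Step 8
Reactants: 9 (5S,6R)-5-[(tert-butyldimethylsilyl)oxy]-6-methylcyclohex-1-ene-1-carbaldehyde; 11 (buta-1,3-dien-2-yloxy)triisopropylsilane
Product: 12 3β-(tert-butyldimethylsilyloxy)-8-(triisopropylsilyloxy)-4β-methyl-11,12,13-trinor-10βH-eremophil-7-en-14-al (cis-fused; 5β-CHO)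
Conditions: Me2AlCl (0.3 equiv), CH2Cl2, −78 → −30 °C
Reagents that add atoms: none
Why: Lewis acid-catalysed Diels–Alder reaction (key step). The nucleophilic diene CH2 bonds to the enal β-carbon (C10), which places the silyl enol ether at C7=C8. The diene adds suprafacially to the face anti to the pseudo-axial C4 methyl (A1,2 strain with CHO) and the OTBS group, which sets C5 (CHO β, cis to C15) and C10 (H β) with cis fusion.

Step 9
Reactants: 12 3β-(tert-butyldimethylsilyloxy)-8-(triisopropylsilyloxy)-4β-methyl-11,12,13-trinor-10βH-eremophil-7-en-14-al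
Product: 14 3β-(tert-butyldimethylsilyloxy)-8-(triisopropylsilyloxy)-4β,5β-dimethyl-11,12,13-trinor-10βH-eremophil-7-ene, via tosylhydrazone 13 (not isolated)
Conditions: TsNHNH2, THF, rt; then catecholborane, CHCl3, 0 °C; then NaOAc·3H2O, reflux
Reagents that add atoms: none
Why: Kabalka reduction of the tosylhydrazone (a mild Wolff–Kishner-type deoxygenation) turns the angular CHO into the C14 methyl without touching either silyl group.

Step 10
Reactants: 14 3β-(tert-butyldimethylsilyloxy)-8-(triisopropylsilyloxy)-4β,5β-dimethyl-11,12,13-trinor-10βH-eremophil-7-ene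
Product: 15 3β-(tert-butyldimethylsilyloxy)-11,12,13-trinor-10βH-eremophil-6-en-8-one
Conditions: Pd(OAc)2 (1.1 equiv), MeCN, 45 °C
Reagents that add atoms: none
Why: Saegusa–Ito oxidation; the C7 palladium enolate can β-hydride eliminate only toward C6, so the Diels–Alder regiochemistry fixes the enone as C6=C7–C8=O.

Step 11
Reactants: 15 3β-(tert-butyldimethylsilyloxy)-11,12,13-trinor-10βH-eremophil-6-en-8-one
Product: 16 3β-hydroxy-11,12,13-trinor-10βH-eremophil-6-en-8-one
Conditions: HF·pyridine, THF, 0 °C → rt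
Reagents that add atoms: none
Why: Fluoride-mediated cleavage of the secondary TBS ether; the enone is inert.

Step 12
Reactants: 16 3β-hydroxy-11,12,13-trinor-10βH-eremophil-6-en-8-one
Product: 17 3α-(3-methylbut-2-enoyloxy)-11,12,13-trinor-10βH-eremophil-6-en-8-one
Conditions: 3-methylbut-2-enoic acid, PPh3, DIAD, toluene, 0 °C → rt
Reagents that add atoms: 3-methylbut-2-enoic acid, CC(C)=CC(=O)O
Why: Mitsunobu esterification; SN2 inversion converts 3β-OH into the 3α ester (3R, trans to the C4 methyl) and installs the first senecioate.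

Step 13
Reactants: 17 3α-(3-methylbut-2-enoyloxy)-11,12,13-trinor-10βH-eremophil-6-en-8-one
Product: 19 9β-hydroxy-3α-(3-methylbut-2-enoyloxy)-11,12,13-trinor-10βH-eremophil-6-en-8-one, via lithium dienolate 18 (not isolated)
Conditions: LiHMDS, THF, −78 °C; then 2-(phenylsulfonyl)-3-phenyloxaziridine, −78 °C; aq. NH4Cl
Reagents that add atoms: 2-(phenylsulfonyl)-3-phenyloxaziridine (Davis reagent), O=S(=O)(N1OC1c1ccccc1)c1ccccc1
Why: Kinetic α′-deprotonation of the enone (C9 is the only accessible α-CH2) and Davis oxidation. With the 3α ester equatorial, the oxidant approaches C9 from the β face, anti to the ring-A bond (C5–C4) that is axial on ring B, giving the equatorial 9β-OH (9R).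

Step 14
Reactants: 19 9β-hydroxy-3α-(3-methylbut-2-enoyloxy)-11,12,13-trinor-10βH-eremophil-6-en-8-one
Product: 20 3α,9β-bis(3-methylbut-2-enoyloxy)-11,12,13-trinor-10βH-eremophil-6-en-8-one
Conditions: 3-methylbut-2-enoyl chloride, pyridine, DMAP (cat.), CH2Cl2, 0 °C
Reagents that add atoms: 3-methylbut-2-enoyl chloride, CC(C)=CC(=O)Cl
Why: Acylation with retention at C9; pyridine rather than Et3N avoids vinylketene formation and deconjugation of the senecioyl group.

Step 15
Reactants: 20 3α,9β-bis(3-methylbut-2-enoyloxy)-11,12,13-trinor-10βH-eremophil-6-en-8-one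
Product: 21 7-iodo-3α,9β-bis(3-methylbut-2-enoyloxy)-11,12,13-trinor-10βH-eremophil-6-en-8-one
Conditions: I2, pyridine, CH2Cl2, rt
Reagents that add atoms: iodine, II
Why: Johnson α-iodination of the enone (pyridine addition, iodination, elimination); the electron-poor senecioate alkenes do not react.

Step 16
Reactants: 21 7-iodo-3α,9β-bis(3-methylbut-2-enoyloxy)-11,12,13-trinor-10βH-eremophil-6-en-8-one
Product: 22 3α,9β-bis(3-methylbut-2-enoyloxy)-10βH-eremophila-6,11-dien-8-one
Conditions: tributyl(isopropenyl)stannane, Pd2(dba)3 (cat.), AsPh3, CuI (cat.), NMP, 40 °C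
Reagents that add atoms: tributyl(prop-1-en-2-yl)stannane, CCCC[Sn](CCCC)(CCCC)C(C)=C
Why: Stille coupling of the α-iodoenone under neutral conditions installs C11–C13 without touching the α-acyloxy ketone.

Step 17
Reactants: 22 3α,9β-bis(3-methylbut-2-enoyloxy)-10βH-eremophila-6,11-dien-8-one
Product: 23 (3R,4R,5R,7R,9R,10S)-3α,9β-bis(3-methylbut-2-enoyloxy)-10βH-eremophil-11-en-8-one (target)
Conditions: [(Ph3P)CuH]6, benzene, H2O (degassed), rt
Reagents that add atoms: none
Why: Stryker conjugate reduction delivers hydride to C6 of the enone only (the β,β-disubstituted senecioates are inert). The copper dienolate is protonated at the α-carbon C7, giving the β,γ-unsaturated ketone; the 7β-isopropenyl group is equatorial and is the strongly preferred epimer, reached directly or by brief enol-mediated equilibration.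

**Compound list**
1 | 2-methylcyclohex-2-en-1-one | CC1=CCCCC1=O | starting material
2 | (S)-2-methylcyclohex-2-en-1-ol | O[C@H]1CCCC=C1C | intermediate
3 | (S)-tert-butyldimethyl[(2-methylcyclohex-2-en-1-yl)oxy]silane | CC(C)(C)[Si](C)(C)O[C@H]1CCCC=C1C | intermediate
4 | alkylborane: 5 with BH2 in place of OH, same configuration | CC(C)(C)[Si](C)(C)O[C@H]1CCC[C@H](B)[C@H]1C | intermediate
5 | (1S,2R,3S)-3-[(tert-butyldimethylsilyl)oxy]-2-methylcyclohexan-1-ol | CC(C)(C)[Si](C)(C)O[C@H]1CCC[C@H](O)[C@H]1C | intermediate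
6 | (2S,3S)-3-[(tert-butyldimethylsilyl)oxy]-2-methylcyclohexan-1-one | CC(C)(C)[Si](C)(C)O[C@H]1CCCC(=O)[C@H]1C | intermediate
7 | potassium enolate of 6 (C1=C6) | CC(C)(C)[Si](C)(C)O[C@H]1CCC=C([O-])[C@H]1C.[K+] | intermediate
8 | (5S,6S)-5-[(tert-butyldimethylsilyl)oxy]-6-methylcyclohex-1-en-1-yl trifluoromethanesulfonate | CC(C)(C)[Si](C)(C)O[C@H]1CCC=C(OS(=O)(=O)C(F)(F)F)[C@H]1C | intermediate
9 | (5S,6R)-5-[(tert-butyldimethylsilyl)oxy]-6-methylcyclohex-1-ene-1-carbaldehyde | CC(C)(C)[Si](C)(C)O[C@H]1CCC=C(C=O)[C@H]1C | intermediate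
10 | but-3-en-2-one (methyl vinyl ketone) | CC(=O)C=C | starting material
11 | (buta-1,3-dien-2-yloxy)triisopropylsilane | C=CC(=C)O[Si](C(C)C)(C(C)C)C(C)C | intermediate
12 | 3β-(TBSO)-8-(TIPSO)-4β-methyl-11,12,13-trinor-10βH-eremophil-7-en-14-al (cis-fused, 5β-CHO) | C=1C[C@@]2(C=O)[C@H](CC[C@H](O[Si](C)(C)C(C)(C)C)[C@@H]2C)CC=1O[Si](C(C)C)(C(C)C)C(C)C | intermediate
13 | C14 N-tosylhydrazone of 12 | C=1C[C@@]2(/C=N/NS(=O)(=O)c3ccc(C)cc3)[C@H](CC[C@H](O[Si](C)(C)C(C)(C)C)[C@@H]2C)CC=1O[Si](C(C)C)(C(C)C)C(C)C | intermediate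
14 | 3β-(TBSO)-8-(TIPSO)-4β,5β-dimethyl-11,12,13-trinor-10βH-eremophil-7-ene | C=1C[C@@]2(C)[C@H](CC[C@H](O[Si](C)(C)C(C)(C)C)[C@@H]2C)CC=1O[Si](C(C)C)(C(C)C)C(C)C | intermediate
15 | 3β-(TBSO)-11,12,13-trinor-10βH-eremophil-6-en-8-one | C1=C[C@@]2(C)[C@H](CC[C@H](O[Si](C)(C)C(C)(C)C)[C@@H]2C)CC1=O | intermediate
16 | 3β-hydroxy-11,12,13-trinor-10βH-eremophil-6-en-8-one | C1=C[C@@]2(C)[C@H](CC[C@H](O)[C@@H]2C)CC1=O | intermediate
17 | 3α-(3-methylbut-2-enoyloxy)-11,12,13-trinor-10βH-eremophil-6-en-8-one | C1=C[C@@]2(C)[C@H](CC[C@@H](OC(=O)C=C(C)C)[C@@H]2C)CC1=O | intermediate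
18 | lithium 6,8-dienolate of 17 | C1=C[C@@]2(C)[C@H](CC[C@@H](OC(=O)C=C(C)C)[C@@H]2C)C=C1[O-].[Li+] | intermediate
19 | 9β-hydroxy-3α-(3-methylbut-2-enoyloxy)-11,12,13-trinor-10βH-eremophil-6-en-8-one | C1=C[C@@]2(C)[C@H](CC[C@@H](OC(=O)C=C(C)C)[C@@H]2C)[C@@H](O)C1=O | intermediate
20 | 3α,9β-bis(3-methylbut-2-enoyloxy)-11,12,13-trinor-10βH-eremophil-6-en-8-one | C1=C[C@@]2(C)[C@H](CC[C@@H](OC(=O)C=C(C)C)[C@@H]2C)[C@@H](OC(=O)C=C(C)C)C1=O | intermediate
21 | 7-iodo-3α,9β-bis(3-methylbut-2-enoyloxy)-11,12,13-trinor-10βH-eremophil-6-en-8-one | IC1=C[C@@]2(C)[C@H](CC[C@@H](OC(=O)C=C(C)C)[C@@H]2C)[C@@H](OC(=O)C=C(C)C)C1=O | intermediate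
22 | 3α,9β-bis(3-methylbut-2-enoyloxy)-10βH-eremophila-6,11-dien-8-one | C=C(C)C1=C[C@@]2(C)[C@H](CC[C@@H](OC(=O)C=C(C)C)[C@@H]2C)[C@@H](OC(=O)C=C(C)C)C1=O | intermediate
23 | (3R,4R,5R,7R,9R,10S)-3α,9β-bis(3-methylbut-2-enoyloxy)-10βH-eremophil-11-en-8-one | C=C(C)[C@H]1C[C@@]2(C)[C@H](CC[C@@H](OC(=O)C=C(C)C)[C@@H]2C)[C@@H](OC(=O)C=C(C)C)C1=O | target

**Totals.** 17 steps in all. The longest linear sequence is 16 steps (1 → 23 through steps 1–6 and 8–17); step 7 is a one-step side branch.

**Steps most likely to fail, with fallbacks**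

Step 8 (Diels–Alder). The dienophile is a hindered trisubstituted enal, and Mukaiyama-type aldol attack of the siloxy diene on the aldehyde could compete. The fallback sets out from 9 and returns at 16. Compound 9 is heated without Lewis acid in toluene (60–80 °C) with the much more nucleophilic, commercial Rawal diene, (E)-1-(dimethylamino)-3-(tert-butyldimethylsilyloxy)buta-1,3-diene. This gives the 6β-dimethylamino C7=C8 silyl enol ether aldehyde F1 with the same regio- and facial sense. Its formyl group is deoxygenated as in step 9 through the tosylhydrazone F2 to the 5β-methyl amino silyl enol ether F3. Aqueous HF in MeCN then hydrolyses the enol ether, eliminates dimethylamine to the enone and removes the TBS ether, giving 16 directly. Steps 7–11 are bypassed.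

Step 12 (Mitsunobu inversion). The C3 carbinol is hindered and flanked by anti-periplanar hydrogens, so E2 elimination may compete. The fallback sets out from 16 and returns at 17. Compound 16 is converted with ClCH2SO2Cl/pyridine (0 °C) into the 3β-chloromethanesulfonate F4. This is displaced with cesium 3-methylbut-2-enoate and 18-crown-6 in toluene at 60 °C (SN2 with inversion) to give 17.

Step 17 (CuH reduction). Hydride must reach a neopentyl β-carbon, C7 protonation may give epimers, and the product can slip into the conjugated 7(11)-ene. The fallback sets out from 20 and returns at 23, replacing steps 15–17. Rh-catalysed 1,4-hydrosilylation of 20 (Et3SiH, (Ph3P)3RhCl, benzene, 50 °C) gives the regiodefined 8-triethylsilyl enol ether F5. Palladium-catalysed α-alkenylation with 2-bromopropene (Pd(OAc)2/P(t-Bu)3, ZnF2, CsF, DMF, 60 °C) then forms the C7–C11 bond and gives 23.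

**Further compounds**
F1 | step 8 | 6β-(dimethylamino)-3β,8-bis(tert-butyldimethylsilyloxy)-4β-methyl-11,12,13-trinor-10βH-eremophil-7-en-14-al | C=1[C@@H](N(C)C)[C@@]2(C=O)[C@H](CC[C@H](O[Si](C)(C)C(C)(C)C)[C@@H]2C)CC=1O[Si](C)(C)C(C)(C)C
F2 | step 8 | C14 N-tosylhydrazone of F1 (not isolated) | C=1[C@@H](N(C)C)[C@@]2(/C=N/NS(=O)(=O)c3ccc(C)cc3)[C@H](CC[C@H](O[Si](C)(C)C(C)(C)C)[C@@H]2C)CC=1O[Si](C)(C)C(C)(C)C
F3 | step 8 | 6β-(dimethylamino)-3β,8-bis(tert-butyldimethylsilyloxy)-4β,5β-dimethyl-11,12,13-trinor-10βH-eremophil-7-ene | C=1[C@@H](N(C)C)[C@@]2(C)[C@H](CC[C@H](O[Si](C)(C)C(C)(C)C)[C@@H]2C)CC=1O[Si](C)(C)C(C)(C)C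
F4 | step 12 | 3β-(chloromethanesulfonyloxy)-11,12,13-trinor-10βH-eremophil-6-en-8-one | C1=C[C@@]2(C)[C@H](CC[C@H](OS(=O)(=O)CCl)[C@@H]2C)CC1=O
F5 | step 17 | 8-(triethylsilyloxy)-3α,9β-bis(3-methylbut-2-enoyloxy)-11,12,13-trinor-10βH-eremophil-7-ene | C=1C[C@@]2(C)[C@H](CC[C@@H](OC(=O)C=C(C)C)[C@@H]2C)[C@@H](OC(=O)C=C(C)C)C=1O[Si](CC)(CC)CC
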